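## Retrosynthetic overview

1. Target ⇒ tris-MOM flavanone ⇒ 2'-hydroxychalcone. Ring C closes last through the O1–C2 bond, which also sets C-2. Only the phenol next to the ring C–H is free, so only the 6-substituted flavanone can form.
2. Chalcone ⇒ ring A acetophenone + ring B aldehyde by Claisen–Schmidt condensation. The aldehyde comes from resorcinol by formylation, 4-O-MOM protection and 2-O-methylation.
3. Acetophenone ⇒ 4-lavandulyl-3,5-bis(MOM)phenol by ortho-lithiation and Weinreb acetylation.
4. The lavandulyl chain is grown on ring A by three successive 1,2-shifts from boron to carbon. These are aryl→CH2 (chloromethyl boronate), benzyl→C-2'' (chiral lithiated benzoate, sets the side-chain centre) and C-2''→isopropenyl (Zweifel).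
5. Ring A core ⇒ resorcinol by MOM protection and C-5 C–H borylation/oxidation. Rings A and B are bought as benzene rings, and ring C is the only ring made (step 12).

Assumption: the SMILES is read as the (2S)-flavanone carrying a (2S)-lavandulyl group at C-6, and step 12 is written for the enantiomer of the tert-leucine-derived catalyst that favours Si-face attack (both mirror images are equally accessible).

## Route

Step 1
Reactants: 1 resorcinol
Product: 2 1,3-bis(methoxymethoxy)benzene
Conditions: MOMCl (2.5 equiv), iPr2NEt (3 equiv), CH2Cl2, 0 °C to rt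
Reagents that add atoms: chloromethyl methyl ether, COCCl
Why: Williamson-type O-alkylation protects both phenols as MOM acetals, which later act as ortho-directing groups and as the regiochemical lock for ring C closure.

Step 2
Reactants: 2 1,3-bis(methoxymethoxy)benzene
Product: 4 3,5-bis(methoxymethoxy)phenol, via arylboronic ester 3 (not isolated)
Conditions: [Ir(OMe)(cod)]2 (1 mol %), 4,4'-di-tert-butyl-2,2'-bipyridine (2 mol %), B2pin2 (0.6 equiv), THF, 80 °C; then 30 % H2O2, aq NaOH, 0 °C to rt
Reagents that add atoms: hydrogen peroxide, OO; bis(pinacolato)diboron, CC1(C)OB(OC1(C)C)B1OC(C)(C)C(C)(C)O1 (its boron stays only in 3)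
Why: Sterically controlled iridium-catalysed aromatic C–H borylation reaches only C-5 (the one C–H without an ortho substituent), and hydroperoxide oxidation of the C–B bond (aryl shift from boron to oxygen) gives the 1,3,5-trioxygenated ring with one oxygen left free and so distinguished.

Step 3
Reactants: 4 3,5-bis(methoxymethoxy)phenol
Product: 5 [3,5-bis(methoxymethoxy)phenoxy](tert-butyl)dimethylsilane
Conditions: TBSCl (1.2 equiv), imidazole (2 equiv), DMF, rt
Reagents that add atoms: tert-butyldimethylsilyl chloride, CC(C)(C)[Si](C)(C)Cl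
Why: Standard phenol silylation gives a bulky, non-coordinating OTBS group that shields its two ortho positions, so the next lithiation can only occur between the two MOM ethers.

Step 4
Reactants: 5 [3,5-bis(methoxymethoxy)phenoxy](tert-butyl)dimethylsilane
Product: 8 tert-butyl{3,5-bis(methoxymethoxy)-4-[(4,4,5,5-tetramethyl-1,3,2-dioxaborolan-2-yl)methyl]phenoxy}dimethylsilane, via aryllithium 6 (not isolated), via chloromethyl boronate complex 7 (not isolated)
Conditions: n-BuLi (1.1 equiv), THF, 0 °C, 1 h; ClCH2Bpin (1.2 equiv), −78 °C to rt, 12 h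
Reagents that add atoms: 2-(chloromethyl)-4,4,5,5-tetramethyl-1,3,2-dioxaborolane, ClCB1OC(C)(C)C(C)(C)O1
Why: Directed ortho-metalation between the two MOM ethers is followed by a Matteson-type homologation, in which the electron-rich aryl group of the boronate complex makes a 1,2-shift from boron to carbon with loss of chloride and forms the ring A–CH2 bond.

Step 5
Reactants: 9 5-bromo-2-methylpent-2-ene
Product: 10 4-methylpent-3-en-1-yl 2,4,6-triisopropylbenzoate
Conditions: 2,4,6-triisopropylbenzoic acid (1.0 equiv), K2CO3 (1.5 equiv), DMF, 60 °C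
Reagents that add atoms: 2,4,6-triisopropylbenzoic acid, CC(C)c1cc(C(C)C)c(C(=O)O)c(C(C)C)c1
Why: SN2 O-alkylation of the hindered carboxylate gives the benzoate that serves in step 6 as both the directing group for lithiation and the leaving group.

Step 6
Reactants: 10 4-methylpent-3-en-1-yl 2,4,6-triisopropylbenzoate; 8 benzylic boronic ester
Product: 13 tert-butyl{3,5-bis(methoxymethoxy)-4-[(2S)-5-methyl-2-(4,4,5,5-tetramethyl-1,3,2-dioxaborolan-2-yl)hex-4-en-1-yl]phenoxy}dimethylsilane, via lithiated benzoate 11 (not isolated), via boronate complex 12 (not isolated)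
Conditions: 10 (1.3 equiv), s-BuLi (1.3 equiv), (+)-sparteine (1.3 equiv), Et2O, −78 °C, 5 h; 8 (1.0 equiv), −78 °C, 1 h; then reflux, 12 h
Reagents that add atoms: none
Why: In this lithiation–borylation, (+)-sparteine-mediated asymmetric deprotonation removes the pro-R hydrogen to give the (R)-carbenoid, which is borylated with retention, and the benzyl group then makes an anti-periplanar 1,2-shift from boron to carbon with inversion and loss of the benzoate, setting the side-chain centre as (S).

Step 7
Reactants: 13 (S)-secondary boronic ester; 14 2-bromopropene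
Product: 19 3,5-bis(methoxymethoxy)-4-[(2S)-5-methyl-2-(prop-1-en-2-yl)hex-4-en-1-yl]phenol, via isopropenyllithium 15 (not isolated), via alkenyl boronate complex 16 (not isolated), via iodo boronic ester 17 (not isolated), via silyl ether 18 (not isolated)
Conditions: 14 (2 equiv), t-BuLi (4 equiv), THF/Et2O, −78 °C; 13, −78 °C; I2 (2 equiv), THF, −78 °C; NaOMe (4 equiv), MeOH, −78 °C to rt; aq Na2S2O3 wash; crude, TBAF (1.2 equiv), THF, 0 °C
Reagents that add atoms: none
Why: In this Zweifel olefination, iodonium activation of the isopropenyl boronate complex triggers a stereoretentive 1,2-shift of the secondary alkyl group from boron to carbon, methoxide-induced anti-elimination of boron and iodide completes the (S)-lavandulyl chain, and fluoride then frees the phenol after excess iodine has been washed out.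

Step 8
Reactants: 19 lavandulyl phenol; 20 N-methoxy-N-methylacetamide
Product: 22 1-{6-hydroxy-2,4-bis(methoxymethoxy)-3-[(2S)-5-methyl-2-(prop-1-en-2-yl)hex-4-en-1-yl]phenyl}ethan-1-one, via dilithio phenoxide 21 (not isolated)
Conditions: n-BuLi (2.3 equiv), TMEDA (2.3 equiv), THF, −78 to 0 °C, 2 h; 20 (1.5 equiv), −78 °C to rt; aq NH4Cl
Reagents that add atoms: none
Why: Directed ortho-metalation of the lithium phenoxide can only occur at the two equivalent C–H positions flanked by OLi and OMOM (cooperative directing groups), and the Weinreb ketone synthesis stops cleanly at the o-hydroxyacetophenone without touching the remote stereocentre.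

Step 9
Reactants: 1 resorcinol
Product: 24 2,4-dihydroxybenzaldehyde, via iminium salt 23 (not isolated)
Conditions: POCl3 (1.15 equiv), DMF (1.3 equiv), MeCN, −15 °C to rt; then H2O, 50 °C
Reagents that add atoms: N,N-dimethylformamide, CN(C)C=O; water, O
Why: Vilsmeier–Haack formylation attacks the most activated and least hindered position (C-4 of resorcinol), and the precipitated iminium salt is hydrolysed to the aldehyde.

Step 10
Reactants: 24 2,4-dihydroxybenzaldehyde
Product: 26 2-methoxy-4-(methoxymethoxy)benzaldehyde, via mono-MOM aldehyde 25 (not isolated)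
Conditions: K2CO3 (3 equiv), MOMCl (1.05 equiv), acetone, 0 °C to rt; then MeI (2 equiv), reflux
Reagents that add atoms: chloromethyl methyl ether, COCCl; iodomethane, CI
Why: In this sequential Williamson etherification the 2-OH is held in a hydrogen bond to the aldehyde, so the 4-OH takes the single equivalent of MOMCl first and the remaining 2-OH is then methylated in the same flask.

Step 11
Reactants: 22 ring A acetophenone; 26 ring B aldehyde
Product: 27 (2E)-1-{6-hydroxy-2,4-bis(methoxymethoxy)-3-[(2S)-5-methyl-2-(prop-1-en-2-yl)hex-4-en-1-yl]phenyl}-3-[2-methoxy-4-(methoxymethoxy)phenyl]prop-2-en-1-one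
Conditions: KOH (50 % aq), EtOH, rt, 48 h; cold dilute citric acid to pH 6
Reagents that add atoms: none
Why: Claisen–Schmidt condensation (aldol addition then E1cB dehydration) gives the (E)-chalcone, which stays open in strong base as its chelated phenoxide, and MOM ethers and alkenes are inert to KOH.

Step 12
Reactants: 27 2'-hydroxychalcone
Product: 28 (2S)-2-[2-methoxy-4-(methoxymethoxy)phenyl]-5,7-bis(methoxymethoxy)-6-[(2S)-5-methyl-2-(prop-1-en-2-yl)hex-4-en-1-yl]-2,3-dihydro-4H-chromen-4-one
Conditions: 1-[3,5-bis(trifluoromethyl)phenyl]-3-(3,3-dimethyl-1-{[tris(4-methoxyphenyl)phosphoranylidene]amino}butan-2-yl)thiourea (10 mol %, as whichever single enantiomer gives the (2S)-flavanone), toluene, −20 °C, 72 h; AcOH quench at −20 °C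
Reagents that add atoms: none
Why: Proposed new method: a bifunctional iminophosphorane–thiourea superbase has not been used for the 6-endo-trig oxa-Michael closure of an unactivated 2'-hydroxychalcone; the iminophosphorane fully deprotonates the chelated phenol, the thiourea binds the s-cis enone carbonyl, the tight chiral ion pair delivers the phenoxide to the Si face of C-β to set (2S) under catalyst control (the side-chain centre is too remote to interfere), the enolate is protonated by the iminophosphonium ion, low temperature and the cold acid quench hold back retro-oxa-Michael racemisation, and the MOM ether on the other ortho oxygen allows only the 6-lavandulyl regioisomer; the closest known reaction types are the cinchona–thiourea oxa-Michael cyclisation of ester-activated 2'-hydroxychalcones and the iminophosphorane-catalysed intramolecular oxa-Michael addition of alcohols to unsaturated esters and amides.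

Step 13
Reactants: 28 tris-MOM flavanone
Product: 29 (2S)-5,7-dihydroxy-2-(4-hydroxy-2-methoxyphenyl)-6-[(2S)-5-methyl-2-(prop-1-en-2-yl)hex-4-en-1-yl]-2,3-dihydro-4H-chromen-4-one (target)
Conditions: 3 M HCl (aq)/MeOH 1:5, 45 °C, 3 h; NaHCO3 work-up
Reagents that add atoms: none
Why: Acid-catalysed acetal exchange with methanol removes all three MOM groups under conditions proven on prenylated flavanones, too mild to add the phenols across the side-chain alkenes and non-basic, so C-2 cannot epimerise by ring opening.

## Compound list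

1 | resorcinol | Oc1cccc(O)c1 | starting material
2 | 1,3-bis(methoxymethoxy)benzene | COCOc1cccc(OCOC)c1 | intermediate
3 | 2-[3,5-bis(methoxymethoxy)phenyl]-4,4,5,5-tetramethyl-1,3,2-dioxaborolane | COCOc1cc(OCOC)cc(c1)B1OC(C)(C)C(C)(C)O1 | intermediate
4 | 3,5-bis(methoxymethoxy)phenol | COCOc1cc(O)cc(OCOC)c1 | intermediate
5 | [3,5-bis(methoxymethoxy)phenoxy](tert-butyl)dimethylsilane | COCOc1cc(O[Si](C)(C)C(C)(C)C)cc(OCOC)c1 | intermediate
6 | [4-(tert-butyldimethylsilyloxy)-2,6-bis(methoxymethoxy)phenyl]lithium | [Li]c1c(OCOC)cc(O[Si](C)(C)C(C)(C)C)cc1OCOC | intermediate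
7 | lithium (chloromethyl)[4-(tert-butyldimethylsilyloxy)-2,6-bis(methoxymethoxy)phenyl](pinacolato)borate | [Li+].ClC[B-]1(OC(C)(C)C(C)(C)O1)c1c(OCOC)cc(O[Si](C)(C)C(C)(C)C)cc1OCOC | intermediate
8 | tert-butyl{3,5-bis(methoxymethoxy)-4-[(4,4,5,5-tetramethyl-1,3,2-dioxaborolan-2-yl)methyl]phenoxy}dimethylsilane | COCOc1cc(O[Si](C)(C)C(C)(C)C)cc(OCOC)c1CB1OC(C)(C)C(C)(C)O1 | intermediate
9 | 5-bromo-2-methylpent-2-ene | CC(C)=CCCBr | starting material
10 | 4-methylpent-3-en-1-yl 2,4,6-triisopropylbenzoate | CC(C)=CCCOC(=O)c1c(C(C)C)cc(C(C)C)cc1C(C)C | intermediate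
11 | (1R)-1-lithio-4-methylpent-3-en-1-yl 2,4,6-triisopropylbenzoate, present as its (+)-sparteine complex | [Li][C@H](CC=C(C)C)OC(=O)c1c(C(C)C)cc(C(C)C)cc1C(C)C | intermediate
12 | lithium {[4-(tert-butyldimethylsilyloxy)-2,6-bis(methoxymethoxy)phenyl]methyl}[(1R)-4-methyl-1-(2,4,6-triisopropylbenzoyloxy)pent-3-en-1-yl](pinacolato)borate | [Li+].COCOc1cc(O[Si](C)(C)C(C)(C)C)cc(OCOC)c1C[B-]1(OC(C)(C)C(C)(C)O1)[C@H](CC=C(C)C)OC(=O)c1c(C(C)C)cc(C(C)C)cc1C(C)C | intermediate
13 | tert-butyl{3,5-bis(methoxymethoxy)-4-[(2S)-5-methyl-2-(4,4,5,5-tetramethyl-1,3,2-dioxaborolan-2-yl)hex-4-en-1-yl]phenoxy}dimethylsilane | COCOc1cc(O[Si](C)(C)C(C)(C)C)cc(OCOC)c1C[C@H](CC=C(C)C)B1OC(C)(C)C(C)(C)O1 | intermediate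
14 | 2-bromopropene | C=C(C)Br | starting material
15 | isopropenyllithium (prop-1-en-2-yllithium) | [Li]C(C)=C | intermediate
16 | lithium (prop-1-en-2-yl){(2S)-1-[4-(tert-butyldimethylsilyloxy)-2,6-bis(methoxymethoxy)phenyl]-5-methylhex-4-en-2-yl}(pinacolato)borate | [Li+].COCOc1cc(O[Si](C)(C)C(C)(C)C)cc(OCOC)c1C[C@H](CC=C(C)C)[B-]1(OC(C)(C)C(C)(C)O1)C(C)=C | intermediate
17 | tert-butyl{4-[(2S)-2-[1-iodo-2-(4,4,5,5-tetramethyl-1,3,2-dioxaborolan-2-yl)propan-2-yl]-5-methylhex-4-en-1-yl]-3,5-bis(methoxymethoxy)phenoxy}dimethylsilane, both epimers at the boron-bearing carbon | COCOc1cc(O[Si](C)(C)C(C)(C)C)cc(OCOC)c1C[C@H](CC=C(C)C)C(C)(CI)B1OC(C)(C)C(C)(C)O1 | intermediate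
18 | tert-butyl{3,5-bis(methoxymethoxy)-4-[(2S)-5-methyl-2-(prop-1-en-2-yl)hex-4-en-1-yl]phenoxy}dimethylsilane | COCOc1cc(O[Si](C)(C)C(C)(C)C)cc(OCOC)c1C[C@H](CC=C(C)C)C(C)=C | intermediate
19 | 3,5-bis(methoxymethoxy)-4-[(2S)-5-methyl-2-(prop-1-en-2-yl)hex-4-en-1-yl]phenol | COCOc1cc(O)cc(OCOC)c1C[C@H](CC=C(C)C)C(C)=C | intermediate
20 | N-methoxy-N-methylacetamide | CC(=O)N(C)OC | starting material
21 | lithium 2-lithio-3,5-bis(methoxymethoxy)-4-[(2S)-5-methyl-2-(prop-1-en-2-yl)hex-4-en-1-yl]phenoxide | [Li]Oc1cc(OCOC)c(C[C@H](CC=C(C)C)C(C)=C)c(OCOC)c1[Li] | intermediate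
22 | 1-{6-hydroxy-2,4-bis(methoxymethoxy)-3-[(2S)-5-methyl-2-(prop-1-en-2-yl)hex-4-en-1-yl]phenyl}ethan-1-one | CC(=O)c1c(O)cc(OCOC)c(C[C@H](CC=C(C)C)C(C)=C)c1OCOC | intermediate
23 | N-[(2,4-dihydroxyphenyl)methylidene]-N-methylmethanaminium phosphorodichloridate | C[N+](C)=Cc1ccc(O)cc1O.[O-]P(=O)(Cl)Cl | intermediate
24 | 2,4-dihydroxybenzaldehyde | O=Cc1ccc(O)cc1O | intermediate
25 | 2-hydroxy-4-(methoxymethoxy)benzaldehyde | COCOc1ccc(C=O)c(O)c1 | intermediate
26 | 2-methoxy-4-(methoxymethoxy)benzaldehyde | COCOc1ccc(C=O)c(OC)c1 | intermediate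
27 | (2E)-1-{6-hydroxy-2,4-bis(methoxymethoxy)-3-[(2S)-5-methyl-2-(prop-1-en-2-yl)hex-4-en-1-yl]phenyl}-3-[2-methoxy-4-(methoxymethoxy)phenyl]prop-2-en-1-one | COCOc1ccc(/C=C/C(=O)c2c(O)cc(OCOC)c(C[C@H](CC=C(C)C)C(C)=C)c2OCOC)c(OC)c1 | intermediate
28 | (2S)-2-[2-methoxy-4-(methoxymethoxy)phenyl]-5,7-bis(methoxymethoxy)-6-[(2S)-5-methyl-2-(prop-1-en-2-yl)hex-4-en-1-yl]-2,3-dihydro-4H-chromen-4-one | C=C(C)[C@@H](CC=C(C)C)Cc1c(OCOC)cc2c(c1OCOC)C(=O)C[C@@H](c1ccc(OCOC)cc1OC)O2 | intermediate
29 | (2S)-5,7-dihydroxy-2-(4-hydroxy-2-methoxyphenyl)-6-[(2S)-5-methyl-2-(prop-1-en-2-yl)hex-4-en-1-yl]-2,3-dihydro-4H-chromen-4-one | C=C(C)[C@@H](CC=C(C)C)Cc1c(O)cc2c(c1O)C(=O)C[C@@H](c1ccc(O)cc1OC)O2 | target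

## Step count and risks

Total step count: 13.
Longest linear sequence: 10 (steps 1, 2, 3, 4, 6, 7, 8, 11, 12, 13).
Small amounts of stereoisomers carried from steps 6 and 12 are diastereomers of 28 and 29. They are removed at that stage by chromatography or recrystallisation.

**Step 12 (the proposed new cyclisation).**
- Risk: the electron-rich ring B makes C-β a poor acceptor, and the addition is reversible. The reaction may therefore be slow, and selectivity may erode through ring opening.
- Fallback (known chemistry): this sets out from 27. NaOAc in refluxing EtOH closes ring C without facial control and gives 28 together with its C-2 epimer, the (2R)-flavanone F1.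
- The two compounds are diastereomers and are separated by preparative HPLC on a chiral phase.
- F1 is returned to the same NaOAc equilibration, where it reopens to 27 and recloses, so the material converges on 28, where the route is rejoined.

**Step 8 (second lithiation on the free phenoxide).**
- Risk: ring metalation of the electron-rich phenoxide may be incomplete. It may also compete with allylic metalation or with enolisation of 20.
- Fallback: this sets out from 19. NIS in MeCN at −20 °C iodinates one of the two equivalent positions ortho to the phenol and gives 2-iodo-3,5-bis(methoxymethoxy)-4-[(2S)-5-methyl-2-(prop-1-en-2-yl)hex-4-en-1-yl]phenol F2.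
- n-BuLi (2.1 equiv, THF, −78 °C) first deprotonates the OH and then carries out a fast iodine–lithium exchange. This produces the dilithio species 21 site-specifically.
- Acetylation of 21 with 20 rejoins the route at 22.

**Step 6 (asymmetric lithiation–borylation).**
- Risk: boronate formation with the di-ortho-substituted benzylic boronic ester may be sluggish. Deprotonation of 8, double homologation or a lower enantiomer ratio are also possible.
- Fallback: this sets out from 8. Vinyllithium (Et2O/THF, 0 °C) gives the lithium vinyl boronate complex F3.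
- A conjunctive cross-coupling follows, catalysed by Pd(OAc)2 (2 mol %) and the MandyPhos enantiomer that leads to the (S)-product (THF, 60 °C). The coupling partner is 2-methylprop-1-en-1-yl trifluoromethanesulfonate F4, made from isobutyraldehyde, Tf2O and 2,6-di-tert-butyl-4-methylpyridine.
- This coupling induces the benzyl 1,2-shift from boron to the α-carbon while the alkenyl group is joined to the β-carbon. It gives 13 directly, where the route is rejoined.

## Further compounds

F1 | step 12 | (2R)-2-[2-methoxy-4-(methoxymethoxy)phenyl]-5,7-bis(methoxymethoxy)-6-[(2S)-5-methyl-2-(prop-1-en-2-yl)hex-4-en-1-yl]-2,3-dihydro-4H-chromen-4-one | C=C(C)[C@@H](CC=C(C)C)Cc1c(OCOC)cc2c(c1OCOC)C(=O)C[C@H](c1ccc(OCOC)cc1OC)O2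
F2 | step 8 | 2-iodo-3,5-bis(methoxymethoxy)-4-[(2S)-5-methyl-2-(prop-1-en-2-yl)hex-4-en-1-yl]phenol | Oc1cc(OCOC)c(C[C@H](CC=C(C)C)C(C)=C)c(OCOC)c1I
F3 | step 6 | lithium ethenyl{[4-(tert-butyldimethylsilyloxy)-2,6-bis(methoxymethoxy)phenyl]methyl}(pinacolato)borate | [Li+].COCOc1cc(O[Si](C)(C)C(C)(C)C)cc(OCOC)c1C[B-]1(OC(C)(C)C(C)(C)O1)C=C
F4 | step 6 | 2-methylprop-1-en-1-yl trifluoromethanesulfonate | CC(C)=COS(=O)(=O)C(F)(F)F
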